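**Plan**
1. Numbering: the core is 3,7-dioxabicyclo[3.3.0]octane; ring A = C1, C5, C6, O7, C8 and ring B = C1, C2, O3, C4, C5; C1 carries the acetate, C2 and C6 the aryl groups.
2. Retrosynthetic cuts, in order: the acetate C–O and the two aryl O–Si bonds; then the C1–C2 bond, which opens ring B to a monocyclic oxolan-3-one (ring A with C1 as carbonyl and a CH2–O–CH2Ar chain on C5); then the O3–CH2Ar ether bond, the O7–C8 bond of ring A and, last, the C5–C6 bond.
3. Forward order: C5–C6 is joined first (iridium-catalysed anti-(hydroxymethyl)allylation of silylated vanillin), the second vanillyl unit is attached as an ether at O3, ring A is closed by epoxidation and 5-endo opening and oxidised to the C1 ketone, and ring B is closed last by light.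
4. Enabling feature: in the oxolanone the C1 carbonyl has an ether oxygen (O3), not a C–H, in the γ-position and a benzylic, α-oxygenated C2–H in the δ-position (C1–C5–C4–O3–C2), so the excited ketone takes that hydrogen (1,6-transfer) and the 1,5-biradical closes the C1–C2 bond.
5. Stereochemistry: C6 (S) and C5 (R) come from the chiral catalyst formed from [Ir(cod)Cl]2 and (S)-SEGPHOS (anti through a closed chair transition state); C1 follows from C5 because only the cis-fused bicycle can form; C2 is set by exo placement of the aryl group in the biradical closure.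

Key step: step 8

Notation: Ar = 3-methoxy-4-[(triisopropylsilyl)oxy]phenyl.
Assumption: the catalyst formed from [Ir(cod)Cl]2 and (S)-SEGPHOS is taken to deliver the (1S,2R)-diol in step 2; if the sense of induction proves opposite, the (R)-ligand is used and nothing else changes.

**Step 1**
Reactants: 1 vanillin
Product: 2 3-methoxy-4-[(triisopropylsilyl)oxy]benzaldehyde
Conditions: TIPSCl, imidazole, DMF, rt
Reagents that add atoms: triisopropylsilyl chloride, CC(C)[Si](Cl)(C(C)C)C(C)C
Why: Imidazole-promoted phenol silylation masks the phenol, which would otherwise be alkylated in step 5 and could quench the excited ketone in step 8; the bulky silyl ether should survive the mildly basic steps 2 and 5.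

**Step 2**
Reactants: 2 3-methoxy-4-[(triisopropylsilyl)oxy]benzaldehyde; 3 4-ethenyl-1,3-dioxolan-2-one (vinyl ethylene carbonate, racemic)
Product: 4 (1S,2R)-2-ethenyl-1-Ar-propane-1,3-diol
Conditions: [Ir(cod)Cl]2 (2.5 mol%), (S)-SEGPHOS (5 mol%), 4-cyano-3-nitrobenzoic acid (10 mol%), K3PO4 (5 mol%), i-PrOH (2 equiv), THF, 60 °C
Reagents that add atoms: none
Why: Iridium-catalysed transfer-hydrogenative carbonyl (hydroxymethyl)allylation: ionisation and decarboxylation of 3 give a (hydroxymethyl)-substituted allyliridium whose (E)-σ-allyl form adds to the aldehyde through a closed chair transition state, so the anti relationship follows from the (E)-geometry and both new centres are set by the cyclometalated catalyst formed from [Ir(cod)Cl]2, (S)-SEGPHOS and the nitrobenzoic acid, with isopropanol as terminal reductant.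

**Step 3**
Reactants: 2 3-methoxy-4-[(triisopropylsilyl)oxy]benzaldehyde
Product: 5 {3-methoxy-4-[(triisopropylsilyl)oxy]phenyl}methanol
Conditions: NaBH4, MeOH, 0 °C
Reagents that add atoms: none
Why: Borohydride reduction of an aryl aldehyde is chemoselective and leaves the aryl silyl ether untouched.

**Step 4**
Reactants: 5 {3-methoxy-4-[(triisopropylsilyl)oxy]phenyl}methanol
Product: 6 4-(bromomethyl)-2-methoxy-1-[(triisopropylsilyl)oxy]benzene
Conditions: CBr4, PPh3, CH2Cl2, 0 °C
Reagents that add atoms: carbon tetrabromide, BrC(Br)(Br)Br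
Why: The Appel reaction converts the benzylic alcohol into the bromide under neutral conditions that spare the silyl ether; the reactive bromide is used directly.

**Step 5**
Reactants: 4 (1S,2R)-2-ethenyl-1-Ar-propane-1,3-diol; 6 4-(bromomethyl)-2-methoxy-1-[(triisopropylsilyl)oxy]benzene
Product: 8 (1S,2R)-1-Ar-2-[(ArCH2O)methyl]but-3-en-1-ol, via stannylene acetal 7 (not isolated)
Conditions: Bu2SnO, toluene, reflux (Dean–Stark); then 6, Bu4NI (cat.), toluene, 60 °C
Reagents that add atoms: none
Why: Regioselective O-alkylation through the dibutylstannylene acetal of a 1,3-diol activates the less hindered primary oxygen, so the secondary benzylic hydroxyl stays free and no stereocentre is touched; fluoride additives are avoided because of the aryl silyl ethers.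

**Step 6**
Reactants: 8 (1S,2R)-1-Ar-2-[(ArCH2O)methyl]but-3-en-1-ol
Product: 10 (4S,5S)-5-Ar-4-[(ArCH2O)methyl]oxolan-3-ol (both C3 epimers), via epoxy alcohol 9 (not isolated)
Conditions: mCPBA, CH2Cl2, 0 °C → rt; then CSA (10 mol%), CH2Cl2, 0 °C
Reagents that add atoms: 3-chloroperbenzoic acid, OOC(=O)c1cccc(Cl)c1
Why: Prilezhaev epoxidation of the terminal alkene is followed by acid-catalysed 5-endo opening of the epoxide at its CH2 carbon by the benzylic hydroxyl (SN2 at the primary carbon), so the benzylic C–O bond and both existing stereocentres are retained and the epimeric mixture at the new carbinol converges in step 7.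

**Step 7**
Reactants: 10 (4S,5S)-5-Ar-4-[(ArCH2O)methyl]oxolan-3-ol
Product: 11 (4R,5S)-5-Ar-4-[(ArCH2O)methyl]oxolan-3-one
Conditions: Dess–Martin periodinane, pyridine, CH2Cl2, 0 °C → rt
Reagents that add atoms: none
Why: Dess–Martin oxidation is non-basic, so the β-alkoxy ketone should neither eliminate nor lose the 4,5-trans arrangement, which is in any case the more stable one (the change of the C4 descriptor from 10 to 11 is only a change of CIP priorities).

**Step 8**
Reactants: 11 (4R,5S)-5-Ar-4-[(ArCH2O)methyl]oxolan-3-one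
Product: 12 (1S,2R,5R,6S)-2,6-bis-Ar-3,7-dioxabicyclo[3.3.0]octan-1-ol
Conditions: hν (medium-pressure Hg lamp, Pyrex filter), degassed benzene (0.01 M), rt
Reagents that add atoms: none
Why: Norrish–Yang photocyclisation: n→π* excitation of the C1 ketone is followed by 1,6-hydrogen transfer from the δ-carbon C2 to the carbonyl oxygen through a seven-membered transition state, and the resulting 1,5-biradical (ketyl at C1, α-alkoxybenzyl radical at C2) collapses to the C1–C2 bond. The closest known reaction type is the δ-hydrogen abstraction and cyclisation of β-alkoxy ketones to oxolan-3-ols, which is known also for oxolan-3-ones carrying an (arylmethoxy)methyl side chain. Ring B closes by recombination of the 1,5-biradical to a five-membered ring, a radical–radical coupling and not a polar closure. C1 is controlled by the existing C5 centre, because the three-atom tether can deliver C2 only to the face of the ketyl that gives the cis-fused bicycle, and C2 is controlled sterically, the planar benzylic radical closing with its aryl group on the convex (exo) face, away from the C8 methylene of ring A. The step needs site selectivity in the hydrogen transfer and chemoselectivity against α-cleavage of the excited ketone: the first is secured by the ether oxygen O3 in the γ-position (no accessible γ C–H) and by the weak benzylic, α-oxygenated C2–H bond, the second by the speed of this intramolecular transfer and by the Pyrex filter, which keeps the aryl silyl ethers from absorbing.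

**Step 9**
Reactants: 12 (1S,2R,5R,6S)-2,6-bis-Ar-3,7-dioxabicyclo[3.3.0]octan-1-ol
Product: 13 (1S,2R,5R,6S)-2,6-bis-Ar-3,7-dioxabicyclo[3.3.0]octan-1-yl acetate
Conditions: Ac2O, DMAP, Et3N, CH2Cl2, rt → 40 °C
Reagents that add atoms: acetic anhydride, CC(=O)OC(C)=O
Why: DMAP-catalysed acyl transfer (Steglich-type acylation) is the standard way to esterify a hindered tertiary alcohol, and with both phenols silylated the bridgehead hydroxyl is the only acylable site.

**Step 10**
Reactants: 13 (1S,2R,5R,6S)-2,6-bis-Ar-3,7-dioxabicyclo[3.3.0]octan-1-yl acetate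
Product: 14 1-acetoxypinoresinol, (1S,2R,5R,6S)-2,6-bis(4-hydroxy-3-methoxyphenyl)-3,7-dioxabicyclo[3.3.0]octan-1-yl acetate
Conditions: TBAF, AcOH, THF, 0 °C
Reagents that add atoms: none
Why: Fluoride-induced cleavage of the two aryl silyl ethers, buffered with acetic acid so that no free phenoxide can attack the tertiary acetate, leaves the acetate and the benzylic ethers of the furofuran untouched.

**Compound list**
1 | vanillin (4-hydroxy-3-methoxybenzaldehyde) | COc1cc(C=O)ccc1O | starting material
2 | 3-methoxy-4-[(triisopropylsilyl)oxy]benzaldehyde | COc1cc(C=O)ccc1O[Si](C(C)C)(C(C)C)C(C)C | intermediate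
3 | 4-ethenyl-1,3-dioxolan-2-one (vinyl ethylene carbonate, racemic) | C=CC1COC(=O)O1 | starting material
4 | (1S,2R)-2-ethenyl-1-Ar-propane-1,3-diol | COc1cc([C@@H](O)[C@@H](CO)C=C)ccc1O[Si](C(C)C)(C(C)C)C(C)C | intermediate
5 | {3-methoxy-4-[(triisopropylsilyl)oxy]phenyl}methanol | COc1cc(CO)ccc1O[Si](C(C)C)(C(C)C)C(C)C | intermediate
6 | 4-(bromomethyl)-2-methoxy-1-[(triisopropylsilyl)oxy]benzene | COc1cc(CBr)ccc1O[Si](C(C)C)(C(C)C)C(C)C | intermediate
7 | (4S,5R)-2,2-dibutyl-5-ethenyl-4-Ar-1,3,2-dioxastannane | COc1cc([C@H]2O[Sn](CCCC)(CCCC)OC[C@H]2C=C)ccc1O[Si](C(C)C)(C(C)C)C(C)C | intermediate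
8 | (1S,2R)-1-Ar-2-[(ArCH2O)methyl]but-3-en-1-ol | COc1cc([C@@H](O)[C@@H](COCc2ccc(O[Si](C(C)C)(C(C)C)C(C)C)c(OC)c2)C=C)ccc1O[Si](C(C)C)(C(C)C)C(C)C | intermediate
9 | (1S,2R)-1-Ar-3-(ArCH2O)-2-(oxiran-2-yl)propan-1-ol, both oxirane epimers | COc1cc([C@@H](O)[C@@H](COCc2ccc(O[Si](C(C)C)(C(C)C)C(C)C)c(OC)c2)C2CO2)ccc1O[Si](C(C)C)(C(C)C)C(C)C | intermediate
10 | (4S,5S)-5-Ar-4-[(ArCH2O)methyl]oxolan-3-ol, both C3 epimers | COc1cc([C@H]2OCC(O)[C@@H]2COCc2ccc(O[Si](C(C)C)(C(C)C)C(C)C)c(OC)c2)ccc1O[Si](C(C)C)(C(C)C)C(C)C | intermediate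
11 | (4R,5S)-5-Ar-4-[(ArCH2O)methyl]oxolan-3-one | COc1cc([C@H]2OCC(=O)[C@@H]2COCc2ccc(O[Si](C(C)C)(C(C)C)C(C)C)c(OC)c2)ccc1O[Si](C(C)C)(C(C)C)C(C)C | intermediate
12 | (1S,2R,5R,6S)-2,6-bis-Ar-3,7-dioxabicyclo[3.3.0]octan-1-ol | COc1cc([C@H]2OC[C@]3(O)[C@@H](c4ccc(O[Si](C(C)C)(C(C)C)C(C)C)c(OC)c4)OC[C@H]23)ccc1O[Si](C(C)C)(C(C)C)C(C)C | intermediate
13 | (1S,2R,5R,6S)-2,6-bis-Ar-3,7-dioxabicyclo[3.3.0]octan-1-yl acetate | COc1cc([C@H]2OC[C@]3(OC(C)=O)[C@@H](c4ccc(O[Si](C(C)C)(C(C)C)C(C)C)c(OC)c4)OC[C@H]23)ccc1O[Si](C(C)C)(C(C)C)C(C)C | intermediate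
14 | 1-acetoxypinoresinol, (1S,2R,5R,6S)-2,6-bis(4-hydroxy-3-methoxyphenyl)-3,7-dioxabicyclo[3.3.0]octan-1-yl acetate | COc1cc([C@H]2OC[C@]3(OC(C)=O)[C@@H](c4ccc(O)c(OC)c4)OC[C@H]23)ccc1O | target

**Totals**
Total step count: 10. Longest linear sequence: 9 steps (steps 1, 3, 4, 5, 6, 7, 8, 9, 10), because bromide 6 is itself made from aldehyde 2. The chain through diol 4 (steps 1, 2, 5, 6, 7, 8, 9, 10) has 8 steps.

**Steps most likely to fail**

Step 8. α-Cleavage of the excited oxolanone (ring opening, decarbonylation) or reverse hydrogen transfer may outrun biradical closure, and closure may place the C2 aryl group on the concave face. The fallback sets out from ketone 11 and returns at 12. Bromide 6 and PPh3 (toluene, 80 °C) give {[3-methoxy-4-(triisopropylsilyloxy)phenyl]methyl}triphenylphosphonium bromide F1, which KN(SiMe3)2 (THF, −78 °C) converts into the benzylidene ylide F2 (not isolated). Wittig olefination of 11 should give the 4-(arylmethylidene)oxolane F3 as an E/Z mixture, both isomers being usable. Dihydroxylation (OsO4 cat., NMO, acetone–water) is expected from the face opposite to the C3 side chain and should give the diol F4, with the tertiary hydroxyl trans and the benzylic carbinol carbon cis to the CH2O chain. TFA in wet CH2Cl2 at 0 °C should then ionise the electron-rich benzylic carbinol; the side-chain ether oxygen captures the cation (debenzylative cycloetherification, the silyloxybenzyl group leaving as alcohol 5 after aqueous work-up) and the thermodynamically preferred exo-aryl furofuranol 12 should result.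

Step 6. Under acid the electron-rich benzylic alcohol may ionise (loss of configuration at the aryl-bearing carbon, elimination), the hydroxyl may attack the internal epoxide carbon (oxetane), or the side-chain ether oxygen may open the epoxide in place of the hydroxyl. The fallback sets out from 8 and returns at 10 without any acid. Iridium-catalysed transfer vinylation ([Ir(cod)Cl]2, Na2CO3, vinyl acetate, toluene, 100 °C) should give the vinyl ether F5. Ring-closing metathesis (second-generation Grubbs catalyst, toluene, 70 °C) should give the 2,3-dihydrofuran F6 with loss of ethene. Hydroboration with 9-BBN (THF, rt) places boron on the β-carbon of the enol ether and gives the alkylborane F7 (not isolated), and oxidation with NaBO3·4H2O should return the oxolan-3-ol 10 as one of its C3 epimers.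

Step 2. Insufficient anti/syn or enantioselectivity with the electron-rich aldehyde, an unexpected sense of induction, or further reaction of the product's primary alcohol may erode the stereochemical basis of the route. The fallback sets out from aldehyde 2 and returns at diol 4 with auxiliary control of known sense. (S)-4-Benzyloxazolidin-2-one is acylated (n-BuLi, (E)-but-2-enoyl chloride, THF, −78 °C) to the N-crotonyl imide F8. Bu2BOTf and Et3N (CH2Cl2, −78 °C) give the (Z)-dibutylboron dienolate F9 (not isolated), whose Evans syn-aldol addition to 2 at the α-carbon (−78 → 0 °C; pH 7 buffer, H2O2 work-up) should give the α-vinyl β-hydroxy imide F10. LiBH4 (THF, H2O, 0 °C) cleaves the auxiliary reductively and should give 4, since the Evans syn adduct corresponds to the anti 2-ethenyl-1,3-diol.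

**Further compounds**
F1 | step 8 | {[3-methoxy-4-(triisopropylsilyloxy)phenyl]methyl}triphenylphosphonium bromide | COc1cc(C[P+](c2ccccc2)(c2ccccc2)c2ccccc2)ccc1O[Si](C(C)C)(C(C)C)C(C)C.[Br-]
F2 | step 8 | [3-methoxy-4-(triisopropylsilyloxy)benzylidene]triphenylphosphorane | COc1cc(C=P(c2ccccc2)(c2ccccc2)c2ccccc2)ccc1O[Si](C(C)C)(C(C)C)C(C)C
F3 | step 8 | (2S,3R)-2-Ar-4-(Ar-methylidene)-3-[(ArCH2O)methyl]oxolane, E/Z mixture | COc1cc([C@H]2OCC(=Cc3ccc(O[Si](C(C)C)(C(C)C)C(C)C)c(OC)c3)[C@@H]2COCc2ccc(O[Si](C(C)C)(C(C)C)C(C)C)c(OC)c2)ccc1O[Si](C(C)C)(C(C)C)C(C)C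
F4 | step 8 | (3S,4R,5S)-5-Ar-3-[Ar(hydroxy)methyl]-4-[(ArCH2O)methyl]oxolan-3-ol, epimers at the benzylic carbinol | COc1cc([C@H]2OC[C@](O)(C(O)c3ccc(O[Si](C(C)C)(C(C)C)C(C)C)c(OC)c3)[C@@H]2COCc2ccc(O[Si](C(C)C)(C(C)C)C(C)C)c(OC)c2)ccc1O[Si](C(C)C)(C(C)C)C(C)C
F5 | step 6 | (1S,2R)-1-Ar-1-(ethenyloxy)-2-[(ArCH2O)methyl]but-3-ene | COc1cc([C@@H](OC=C)[C@@H](COCc2ccc(O[Si](C(C)C)(C(C)C)C(C)C)c(OC)c2)C=C)ccc1O[Si](C(C)C)(C(C)C)C(C)C
F6 | step 6 | (2S,3R)-2-Ar-3-[(ArCH2O)methyl]-2,3-dihydrofuran | COc1cc([C@H]2OC=C[C@@H]2COCc2ccc(O[Si](C(C)C)(C(C)C)C(C)C)c(OC)c2)ccc1O[Si](C(C)C)(C(C)C)C(C)C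
F7 | step 6 | 9-{(4R,5S)-5-Ar-4-[(ArCH2O)methyl]oxolan-3-yl}-9-borabicyclo[3.3.1]nonane | COc1cc([C@H]2OCC(B3C4CCCC3CCC4)[C@@H]2COCc2ccc(O[Si](C(C)C)(C(C)C)C(C)C)c(OC)c2)ccc1O[Si](C(C)C)(C(C)C)C(C)C
F8 | step 2 | (4S)-4-benzyl-3-[(E)-but-2-enoyl]-1,3-oxazolidin-2-one | C/C=C/C(=O)N1[C@@H](Cc2ccccc2)COC1=O
F9 | step 2 | (4S)-4-benzyl-3-{(1Z)-1-[(dibutylboranyl)oxy]buta-1,3-dien-1-yl}-1,3-oxazolidin-2-one | C=C/C=C(\OB(CCCC)CCCC)N1[C@@H](Cc2ccccc2)COC1=O
F10 | step 2 | (4S)-4-benzyl-3-{(2S)-2-[(S)-hydroxy(Ar)methyl]but-3-enoyl}-1,3-oxazolidin-2-one | COc1cc([C@@H](O)[C@H](C=C)C(=O)N2[C@@H](Cc3ccccc3)COC2=O)ccc1O[Si](C(C)C)(C(C)C)C(C)C
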